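Retrosynthesis: the two O-protecting groups come off last (acetyl on ring A, methyl on ring B). Two C–C bonds of ring A, the dibromophenol ring, are then cut: C1(OH)–C6(OAr) and C4(Br)–C5(H). The diaryl ether C–O bonds are never cut.
Enabling feature: in ring A the run C1(O)–C2(Br)–C3(H)–C4(Br) is C3–C6 of a 3-acyloxy-4,6-dibromo-2-pyrone. The pair C5(H)–C6(OAr) is the triple bond of an ethynyl ether whose oxygen already carries ring B.
Forward, ring B: it is bought as a catechol mono(2-hydroxyethyl) ether, tribrominated and O-methylated. Its side chain is then taken through the vinyl and bromovinyl ethers to the ethynyl ether, while 3-hydroxy-2-pyrone is dibrominated and acetylated in parallel.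
Forward, ring A: it arises in one operation by [4+2] cycloaddition of the two halves and loss of CO2, with all five bromines and all three oxygens in place. One deprotection ends the route.
Stereochemistry: the target has no stereocentre, so only regiochemistry has to be controlled (two bromination patterns and the orientation of the cycloaddition).

Key step: step 9

Remark on the chemistry: the diaryl ether axis is taken to rotate freely, so the target is treated as achiral. The bromovinyl ether of step 7 is expected as an E/Z mixture, is drawn as its Z isomer and is carried on as the mixture. The transient bridged lactones are racemic, with one enantiomer drawn.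

Step 1
Reactants: 1 3-hydroxy-2H-pyran-2-one
Product: 2 4,6-dibromo-3-hydroxy-2H-pyran-2-one
Conditions: NBS (2.1 equiv), MeCN, 0 → 40 °C, dark
Reagents that add atoms: N-bromosuccinimide, O=C1CCC(=O)N1Br
Why: Electrophilic halogenation of a cyclic dienol: the 3-hydroxyl pushes electron density through C3=C4–C5=C6 onto C4 and C6 (its ortho-like and para-like positions), so two equivalents of NBS should brominate these two carbons and spare C5, which only the weakly donating lactone oxygen activates.

Step 2
Reactants: 2 4,6-dibromo-3-hydroxy-2H-pyran-2-one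
Product: 3 4,6-dibromo-2-oxo-2H-pyran-3-yl acetate
Conditions: Ac2O, H2SO4 (cat.), 0 °C → rt
Reagents that add atoms: acetic anhydride, CC(=O)OC(C)=O
Why: Acid-catalysed O-acetylation of an acidic enol; leaving out amines avoids addition–elimination at the labile C6–Br bond, and the ester turns the donor oxygen on C3 into a weakly withdrawing group, which lowers the diene LUMO for step 9.

Step 3
Reactants: 4 2-(2-hydroxyethoxy)phenol
Product: 5 2,3,4-tribromo-6-(2-hydroxyethoxy)phenol
Conditions: Br2 (3.3 equiv), NaOAc, AcOH, rt → 50 °C
Reagents that add atoms: bromine, BrBr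
Why: Electrophilic aromatic bromination: the free hydroxyl directs two bromines para and ortho to itself and the alkoxy group directs the third to its own para position, which is the pattern of exhaustive halogenation of guaiacol-type 2-alkoxyphenols, while the acetate buffer removes HBr and so protects the primary alcohol.

Step 4
Reactants: 5 2,3,4-tribromo-6-(2-hydroxyethoxy)phenol
Product: 6 2-(3,4,5-tribromo-2-methoxyphenoxy)ethan-1-ol
Conditions: MeI, K2CO3, acetone, 40 °C
Reagents that add atoms: iodomethane, CI
Why: Williamson ether synthesis: carbonate deprotonates only the acidic tribromophenol and not the primary alcohol, so methylation should occur on the phenol oxygen alone.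

Step 5
Reactants: 6 2-(3,4,5-tribromo-2-methoxyphenoxy)ethan-1-ol
Product: 7 1,2,3-tribromo-5-(2-bromoethoxy)-4-methoxybenzene
Conditions: CBr4, PPh3, CH2Cl2, 0 °C → rt
Reagents that add atoms: tetrabromomethane, BrC(Br)(Br)Br
Why: Appel reaction: bromide displaces the alkoxyphosphonium ion of the primary alcohol by SN2 under neutral conditions that leave aryl bromides and both ethers alone.

Step 6
Reactants: 7 1,2,3-tribromo-5-(2-bromoethoxy)-4-methoxybenzene
Product: 8 1,2,3-tribromo-5-(ethenyloxy)-4-methoxybenzene
Conditions: KOt-Bu, THF, 0 °C → rt
Reagents that add atoms: none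
Why: E2 dehydrobromination of a 2-bromoethyl aryl ether with a hindered alkoxide is the standard entry to aryl vinyl ethers; bromide is a far better leaving group than the aryloxide, and the base is too weak to metalate the ring at this temperature.

Step 7
Reactants: 8 1,2,3-tribromo-5-(ethenyloxy)-4-methoxybenzene
Product: 10 (Z)-1,2,3-tribromo-5-[(2-bromoethenyl)oxy]-4-methoxybenzene, via 1,2-dibromoethyl ether 9 (not isolated)
Conditions: Br2, CH2Cl2, −78 °C; then DBU, −78 °C → rt
Reagents that add atoms: bromine, BrBr
Why: Bromine addition to the enol ether double bond followed by amidine-induced loss of HBr is the usual bromination–dehydrobromination route to β-bromo enol ethers; the single ring C–H is far too deactivated to compete, and the alkene geometry does not matter because both isomers lead to the same alkyne.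

Step 8
Reactants: 10 (Z)-1,2,3-tribromo-5-[(2-bromoethenyl)oxy]-4-methoxybenzene
Product: 11 1,2,3-tribromo-5-(ethynyloxy)-4-methoxybenzene
Conditions: KOt-Bu (2 equiv), THF, −40 → 0 °C; then pH 7 buffer, cold
Reagents that add atoms: none
Why: β-Elimination of HBr from a 2-bromovinyl ether is the classical route to ethynyl ethers: the Z isomer has H and Br anti-periplanar and the E isomer follows more slowly, and an alkoxide in place of an organolithium or lithium amide avoids bromine–metal exchange and ring deprotonation.

Step 9
Reactants: 3 4,6-dibromo-2-oxo-2H-pyran-3-yl acetate; 11 1,2,3-tribromo-5-(ethynyloxy)-4-methoxybenzene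
Product: 13 2,4-dibromo-6-(3,4,5-tribromo-2-methoxyphenoxy)phenyl acetate, via bridged bicyclic lactone 12 (not isolated)
Conditions: 3 (1.5 equiv), BHT (cat.), PhMe, 110 °C, Ar, base-washed glass, 11 added slowly by syringe pump; −CO2
Reagents that add atoms: none
Why: The ynol ether HOMO, largest on the terminal CH, adds across C6 and C3 of the electron-poor pyrone diene in a concerted but asynchronous inverse-electron-demand Diels–Alder reaction, with the C6–CH bond leading and the C3–C(OAr) bond following. The 2-oxabicyclo[2.2.2]octadienone 12 should not survive at this temperature and expels CO2 by retro-[4+2], so ring A is closed by an intermolecular [4+2] annulation (two new C–C bonds) and is aromatic without any oxidation step. The closest known reaction type is the 2-pyrone/alkyne cycloaddition–decarboxylation to benzenes, which runs most easily with halogenated or acceptor-substituted pyrones and heteroatom-donor alkynes or enol ethers. The selectivity needed is regiochemical: C6 is the 1,6-acceptor terminus of the dienoate, further polarised by the ring oxygen and its bromine, whereas C3 is the α-carbon of the lactone, so the nucleophilic CH should bond to C6 and the aryloxy carbon should end up next to the acetoxy carbon. The two bromines lower the diene LUMO, the 3-acetoxy group opposes this polarisation far less than an alkoxy group would, and sterics agree because the unsubstituted alkyne carbon meets the brominated C6. The two bridgehead stereocentres of 12 are racemic and vanish with CO2, so no stereocontrol is needed, and slow addition of 11 with a radical inhibitor holds back its self-condensation.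

Step 10
Reactants: 13 2,4-dibromo-6-(3,4,5-tribromo-2-methoxyphenoxy)phenyl acetate
Product: 15 2,3,4-tribromo-6-(3,5-dibromo-2-hydroxyphenoxy)phenol (CNP0266564.0), via aryloxydibromoborane 14 (not isolated)
Conditions: BBr3 (4 equiv), CH2Cl2, −78 °C → rt; then MeOH, 40 °C
Reagents that add atoms: none
Why: Lewis-acid dealkylation of an aryl methyl ether (boron complexation, then bromide attack on the methyl carbon) is the standard unmasking of methoxylated polybromodiphenyl ethers and leaves the diaryl ether and C–Br bonds intact, and the HBr/MeOH formed on quenching solvolyses the B–O bond and transesterifies the activated aryl acetate in the same flask.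

Compound list
1 | 3-hydroxy-2H-pyran-2-one | OC1=CC=COC1=O | starting material
2 | 4,6-dibromo-3-hydroxy-2H-pyran-2-one | OC1=C(Br)C=C(Br)OC1=O | intermediate
3 | 4,6-dibromo-2-oxo-2H-pyran-3-yl acetate | CC(=O)OC1=C(Br)C=C(Br)OC1=O | intermediate
4 | 2-(2-hydroxyethoxy)phenol | OCCOc1ccccc1O | starting material
5 | 2,3,4-tribromo-6-(2-hydroxyethoxy)phenol | OCCOc1cc(Br)c(Br)c(Br)c1O | intermediate
6 | 2-(3,4,5-tribromo-2-methoxyphenoxy)ethan-1-ol | OCCOc1cc(Br)c(Br)c(Br)c1OC | intermediate
7 | 1,2,3-tribromo-5-(2-bromoethoxy)-4-methoxybenzene | BrCCOc1cc(Br)c(Br)c(Br)c1OC | intermediate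
8 | 1,2,3-tribromo-5-(ethenyloxy)-4-methoxybenzene | C=COc1cc(Br)c(Br)c(Br)c1OC | intermediate
9 | 1,2,3-tribromo-5-(1,2-dibromoethoxy)-4-methoxybenzene (racemic, not isolated) | BrCC(Br)Oc1cc(Br)c(Br)c(Br)c1OC | intermediate
10 | (Z)-1,2,3-tribromo-5-[(2-bromoethenyl)oxy]-4-methoxybenzene (Z drawn, E/Z mixture usable) | Br/C=C\Oc1cc(Br)c(Br)c(Br)c1OC | intermediate
11 | 1,2,3-tribromo-5-(ethynyloxy)-4-methoxybenzene | C#COc1cc(Br)c(Br)c(Br)c1OC | intermediate
12 | 1,8-dibromo-3-oxo-5-(3,4,5-tribromo-2-methoxyphenoxy)-2-oxabicyclo[2.2.2]octa-5,7-dien-4-yl acetate (racemic, one enantiomer drawn, not isolated) | O=C1O[C@@]2(Br)C=C(Br)[C@]1(OC(C)=O)C(Oc3cc(Br)c(Br)c(Br)c3OC)=C2 | intermediate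
13 | 2,4-dibromo-6-(3,4,5-tribromo-2-methoxyphenoxy)phenyl acetate | CC(=O)Oc1c(Br)cc(Br)cc1Oc1cc(Br)c(Br)c(Br)c1OC | intermediate
14 | 2,4-dibromo-6-[3,4,5-tribromo-2-(dibromoboranyloxy)phenoxy]phenyl acetate (not isolated) | CC(=O)Oc1c(Br)cc(Br)cc1Oc1cc(Br)c(Br)c(Br)c1OB(Br)Br | intermediate
15 | 2,3,4-tribromo-6-(3,5-dibromo-2-hydroxyphenoxy)phenol | Oc1c(Br)cc(Br)cc1Oc1cc(Br)c(Br)c(Br)c1O | target

Total step count: 10.
Longest linear sequence: 8 steps (4 → 15, steps 3 to 10). The pyrone branch (1 → 3) adds 2 steps.

Steps most likely to fail

Step 9. The crowded, fully substituted diene may react more slowly than the terminal ynol ether oligomerises. The alkyne may also attack C6 and expel bromide instead of closing the second bond. The fallback sets out from 8 and comes back at 15: the diaryl ether is made by C–O coupling and ring A is brominated last. Vinyl ether 8 is hydrolysed (aq HCl, THF) to 3,4,5-tribromo-2-methoxyphenol F1. Chan–Lam coupling of this phenol with commercial (2-methoxyphenyl)boronic acid (Cu(OAc)2, pyridine, 4 Å sieves, CH2Cl2, air, rt) tolerates aryl bromides and should give 1,2,3-tribromo-4-methoxy-5-(2-methoxyphenoxy)benzene F2. BBr3 in CH2Cl2 then frees 2,3,4-tribromo-6-(2-hydroxyphenoxy)phenol F3. Two equivalents of Br2 in AcOH should enter ortho and para to the hydroxyl of the unbrominated ring and give 15, because the only open position of ring B is meta to its hydroxyl and next to a bromine.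

Step 1. Halogenation may stop after the first bromine, stray to C5 or end in oxidative opening of the lactone. The fallback sets out from 1 and comes back at 15: the ring-A bromines are installed after the ring has been built. Compound 1 is acetylated under the conditions of step 2 to 2-oxo-2H-pyran-3-yl acetate F4. Cycloaddition with 11 needs more forcing conditions (xylene, 140 °C) because the LUMO-lowering halogens are missing. It passes through 3-oxo-5-(3,4,5-tribromo-2-methoxyphenoxy)-2-oxabicyclo[2.2.2]octa-5,7-dien-4-yl acetate F5 and, after loss of CO2, gives 2-(3,4,5-tribromo-2-methoxyphenoxy)phenyl acetate F6. K2CO3 in MeOH frees 2-(3,4,5-tribromo-2-methoxyphenoxy)phenol F7. Br2 (2 equiv) in AcOH should brominate ortho and para to the only free hydroxyl, ring B still being masked and deactivated, to give 2,4-dibromo-6-(3,4,5-tribromo-2-methoxyphenoxy)phenol F8. BBr3 then cleaves the methyl ether to give 15.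

Step 8. The base may deprotonate the ring and cause bromine migration, tert-butoxide may add to the triple bond, or the terminal ynol ether may polymerise during isolation. The fallback sets out from 10 and comes back at 13: the second loss of HBr is postponed until after the cycloaddition, where aromatisation drives it and a weak base suffices. The thermally robust bromovinyl ether 10 is heated with 3 and 2,6-lutidine in xylene at 140 °C, or pressed at high pressure first, as an alkyne surrogate. The cycloaddition has the same orientation as step 9 and gives 1,6,8-tribromo-3-oxo-5-(3,4,5-tribromo-2-methoxyphenoxy)-2-oxabicyclo[2.2.2]oct-7-en-4-yl acetate F9. This lactone loses CO2 to cis-2,4,5-tribromo-6-(3,4,5-tribromo-2-methoxyphenoxy)cyclohexa-1,3-dien-1-yl acetate F10. Loss of HBr rather than of the aryloxide, bromide being by far the better leaving group, then aromatises the ring to 13.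

Further compounds
F1 | step 9 | 3,4,5-tribromo-2-methoxyphenol | COc1c(O)cc(Br)c(Br)c1Br
F2 | step 9 | 1,2,3-tribromo-4-methoxy-5-(2-methoxyphenoxy)benzene | COc1ccccc1Oc1cc(Br)c(Br)c(Br)c1OC
F3 | step 9 | 2,3,4-tribromo-6-(2-hydroxyphenoxy)phenol | Oc1ccccc1Oc1cc(Br)c(Br)c(Br)c1O
F4 | step 1 | 2-oxo-2H-pyran-3-yl acetate | CC(=O)OC1=CC=COC1=O
F5 | step 1 | 3-oxo-5-(3,4,5-tribromo-2-methoxyphenoxy)-2-oxabicyclo[2.2.2]octa-5,7-dien-4-yl acetate (racemic, one enantiomer drawn) | O=C1O[C@H]2C=C[C@]1(OC(C)=O)C(Oc3cc(Br)c(Br)c(Br)c3OC)=C2
F6 | step 1 | 2-(3,4,5-tribromo-2-methoxyphenoxy)phenyl acetate | CC(=O)Oc1ccccc1Oc1cc(Br)c(Br)c(Br)c1OC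
F7 | step 1 | 2-(3,4,5-tribromo-2-methoxyphenoxy)phenol | Oc1ccccc1Oc1cc(Br)c(Br)c(Br)c1OC
F8 | step 1 | 2,4-dibromo-6-(3,4,5-tribromo-2-methoxyphenoxy)phenol | Oc1c(Br)cc(Br)cc1Oc1cc(Br)c(Br)c(Br)c1OC
F9 | step 8 | 1,6,8-tribromo-3-oxo-5-(3,4,5-tribromo-2-methoxyphenoxy)-2-oxabicyclo[2.2.2]oct-7-en-4-yl acetate (racemic, cis aryloxy/bromo, endo isomer drawn) | O=C1O[C@@]2(Br)C=C(Br)[C@]1(OC(C)=O)[C@H](Oc3cc(Br)c(Br)c(Br)c3OC)[C@@H]2Br
F10 | step 8 | cis-2,4,5-tribromo-6-(3,4,5-tribromo-2-methoxyphenoxy)cyclohexa-1,3-dien-1-yl acetate (racemic) | CC(=O)OC1=C(Br)C=C(Br)[C@@H](Br)[C@H]1Oc2cc(Br)c(Br)c(Br)c2OC
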